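**Retrosynthetic overview**

1. The target is a C2-symmetric 7,7'-dimer of 2-hydroxy-2-methylbenzofuran-3(2H)-one. Its two labile hemiketal carbons C2/C2' are set late by a twofold catalyst-controlled enolate oxygenation, carried as benzyl carbonates and freed by neutral hydrogenolysis.
2. Key disconnection: in each furanone ring the bonds O1–C7a and C3–C3a are cut. This leaves an aryne across C3a–C7a and the O1–C2–C3(=O) unit of a lactic acid amide; both furanone rings close in one operation on a symmetrical biaryl bis(2-silylaryl triflate).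
3. Enabling feature: O1 and the acyl carbon C3 sit on the adjacent arene carbons C7a and C3a, and C3a has the C4 methoxy group as its other neighbour. The aryne is therefore a 3-alkoxyaryne that takes the oxygen nucleophile at C7a and leaves the carbanion at C3a; the C2 axis through C7–C7' makes the two events identical.
4. The C7–C7' bond is made first, by anodic ortho–ortho coupling of two molecules of the mono-carbamate of 2,3-dimethoxyhydroquinone. The carbamate then directs silylation to C7a and is exchanged for the triflate at C3a.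
5. Ring order: both benzene rings are purchased, the biaryl bond comes first, the two furanone rings last and together.

Key step: step 6

Assumption: the biaryl axis, which the target structure leaves undefined, is not treated as a stereoelement to be controlled, and the hemiketal carbons C2/C2' are taken to epimerise by ring–chain tautomerism under acid or base, so they are released only in the last, neutral step (compound 1 is taken as purchasable; it is otherwise one Na2S2O4 reduction away from the purchasable quinone).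

Remark on descriptors: the carbonates 17 and 18 are (2S,2'S) with the same spatial arrangement at C2/C2' as the (2R,2'R) target, because the carbonate oxygen outranks the ring oxygen O1 whereas the free hydroxyl does not.

**Route**

Step 1
Reactants: 1 2,3-dimethoxybenzene-1,4-diol
Product: 2 4-hydroxy-2,3-dimethoxyphenyl N-isopropylcarbamate
Conditions: i-PrNCO (1 equiv), Et3N (cat.), CH2Cl2, 0 °C to rt, N2
Reagents that add atoms: isopropyl isocyanate CC(C)N=C=O
Why: Base-catalysed carbamoylation of a phenol with an isocyanate on a symmetrical diol, so the only issue is mono versus bis addition, handled by stoichiometry and recycling of 1 and of the bis-carbamate.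

Step 2
Reactants: 2 4-hydroxy-2,3-dimethoxyphenyl N-isopropylcarbamate (two molecules)
Product: 3 2,2'-dihydroxy-3,3',4,4'-tetramethoxy-[1,1'-biphenyl]-5,5'-diyl bis(N-isopropylcarbamate)
Conditions: boron-doped diamond anode, Ni cathode, undivided cell, constant current, MeBu3N O3SOMe, (CF3)2CHOH, 50 °C
Reagents that add atoms: 4-hydroxy-2,3-dimethoxyphenyl N-isopropylcarbamate (the second molecule of 2) COc1c(O)ccc(OC(=O)NC(C)C)c1OC
Why: Anodic dehydrogenative phenol homocoupling of two molecules of a 4-substituted guaiacol-type phenol in a fluorinated alcohol, in which the phenoxyl radical has its para position blocked by the carbamoyloxy group and one ortho position by methoxy, so C–C coupling should occur at the free ortho carbon that becomes C7/C7'.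

Step 3
Reactants: 3 2,2'-dihydroxy-3,3',4,4'-tetramethoxy-[1,1'-biphenyl]-5,5'-diyl bis(N-isopropylcarbamate)
Product: 4 2,2'-bis(benzyloxy)-3,3',4,4'-tetramethoxy-[1,1'-biphenyl]-5,5'-diyl bis(N-isopropylcarbamate)
Conditions: BnOH (2.4 equiv), PPh3, DIAD, THF, 0 °C to rt
Reagents that add atoms: benzyl alcohol OCc1ccccc1
Why: Mitsunobu etherification benzylates both phenols under neutral conditions, which spares the base-labile N–H aryl carbamates that an alkoxide or carbonate benzylation could cleave.

Step 4
Reactants: 4 2,2'-bis(benzyloxy)-3,3',4,4'-tetramethoxy-[1,1'-biphenyl]-5,5'-diyl bis(N-isopropylcarbamate)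
Product: 8 2,2'-bis(benzyloxy)-3,3',4,4'-tetramethoxy-6,6'-bis(trimethylsilyl)-[1,1'-biphenyl]-5,5'-diyl bis(N-isopropylcarbamate), via bis(N-silyl) carbamate 5 (not isolated), via dilithiated bis(N-silyl) carbamate 6 (not isolated), via C-silylated bis(N-silyl) carbamate 7 (not isolated)
Conditions: TBSOTf, TMEDA, Et2O, 0 °C to rt; n-BuLi, TMEDA, −78 °C; TMSCl, −78 °C to rt; aq NaHSO4
Reagents that add atoms: chlorotrimethylsilane C[Si](C)(C)Cl
Why: Directed ortho-metalation of an aryl carbamate whose N–H is masked in situ as the N-silyl derivative lithiates the only remaining ring C–H (the future C7a/C7a'), and silyl quench at −78 °C precedes any anionic Fries rearrangement.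

Step 5
Reactants: 8 2,2'-bis(benzyloxy)-3,3',4,4'-tetramethoxy-6,6'-bis(trimethylsilyl)-[1,1'-biphenyl]-5,5'-diyl bis(N-isopropylcarbamate)
Product: 10 2,2'-bis(benzyloxy)-3,3',4,4'-tetramethoxy-6,6'-bis(trimethylsilyl)-[1,1'-biphenyl]-5,5'-diyl bis(trifluoromethanesulfonate), via bis(2-silylphenol) 9 (not isolated)
Conditions: DBU, Et2NH, MeCN, 40 °C; then PhNTf2, rt
Reagents that add atoms: N-phenylbis(trifluoromethanesulfonimide) O=S(=O)(N(c1ccccc1)S(=O)(=O)C(F)(F)F)C(F)(F)F
Why: E1cB cleavage of the N-monoalkyl carbamate (the isocyanate is trapped by diethylamine) gives the phenoxide, which is triflated in the same pot by sulfonyl transfer, the established one-pot route from ortho-silyl aryl carbamates to 2-silylaryl triflates.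

Step 6
Reactants: 10 2,2'-bis(benzyloxy)-3,3',4,4'-tetramethoxy-6,6'-bis(trimethylsilyl)-[1,1'-biphenyl]-5,5'-diyl bis(trifluoromethanesulfonate); 11 2-hydroxy-N,N-dimethylpropanamide (racemic N,N-dimethyllactamide, two molecules incorporated)
Product: 14 6,6'-bis(benzyloxy)-4,4',5,5'-tetramethoxy-2,2'-dimethyl-[7,7'-bibenzofuran]-3,3'(2H,2'H)-dione (mixture of C2/C2' epimers), via sodium lactamide alkoxide 12 (not isolated), via disodium bis(amino alkoxide) 13 (not isolated)
Conditions: 11 (5 equiv), NaH, THF, 0 °C; then 10, CsF, 18-crown-6, THF, 0 °C to rt; then 1 M aq HCl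
Reagents that add atoms: 2-hydroxy-N,N-dimethylpropanamide (the second molecule of 11) CC(O)C(=O)N(C)C
Why: Proposed new method: fluoride unmasks each 2-silylaryl triflate in turn to an aryne across C3a–C7a, alkoxide 12 adds through oxygen at C7a, and the resulting C3a aryl anion adds to the neighbouring dimethylamide carbonyl, so each O1–C7a/C3–C3a pair forms in one event and the tetrahedral amino alkoxide 13 persists until the acidic work-up releases the ketone. The closest known reaction type is the aryne annulation of salicylate esters to xanthones and of N-protected α-amino esters to indolin-3-ones, extended here to an α-hydroxy amide and run twice on one biaryl. Each furanone ring closes by 5-exo-trig attack of the aryl anion on the amide carbonyl. C2 and C2' arrive as uncontrolled, enolisable C–H centres (racemic 11 suffices) and are set only in step 8. The selectivity needed is oxygen attack at C7a and not at C3a, which the C4 methoxy group flanking the aryne should secure by directing the nucleophile to the distal carbon and stabilising the C3a anion, against the steric bias of the twisted aryl group at C7. The absence of any proton source keeps the aryl anion for ring closure, and the amide (no alkoxide leaving group, no ketone before work-up) keeps a product enolate from competing for aryne.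

Step 7
Reactants: 15 benzyl chloroformate (two molecules)
Product: 16 dibenzyl peroxydicarbonate
Conditions: 30% aq H2O2 (0.5 equiv), aq NaOH, hexane, 0 °C
Reagents that add atoms: hydrogen peroxide OO; benzyl chloroformate (the second molecule of 15) O=C(Cl)OCc1ccccc1
Why: Twofold Schotten–Baumann acylation of hydrogen peroxide by two molecules of the chloroformate, the standard preparation of peroxydicarbonates, gives the electrophilic oxygen source as a solid that is kept cold.

Step 8
Reactants: 14 6,6'-bis(benzyloxy)-4,4',5,5'-tetramethoxy-2,2'-dimethyl-[7,7'-bibenzofuran]-3,3'(2H,2'H)-dione; 16 dibenzyl peroxydicarbonate (two molecules consumed, one per C2)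
Product: 17 (2S,2'S)-6,6'-bis(benzyloxy)-4,4',5,5'-tetramethoxy-2,2'-dimethyl-3,3'-dioxo-2,2',3,3'-tetrahydro-[7,7'-bibenzofuran]-2,2'-diyl dibenzyl bis(carbonate)
Conditions: 16 (2.5 equiv), O-allyl-N-(9-anthracenylmethyl)cinchonidinium bromide (10 mol %), Cs2CO3, toluene, −40 °C, argon
Reagents that add atoms: dibenzyl peroxydicarbonate (the second molecule of 16) O=C(OCc1ccccc1)OOC(=O)OCc1ccccc1
Why: Proposed new method: Cs2CO3 and the chiral quaternary ammonium salt convert each enolisable C2–H ketone into a tight chiral ammonium enolate (both C2 epimers converge on the same planar enolate), which attacks a peroxide oxygen of 16 in an SN2 displacement of benzyl carbonate, so the C2–O bond forms on the enolate face left open by the catalyst and no free hemiketal alkoxide ever appears; the closest known reaction types are the asymmetric phase-transfer α-benzoyloxylation of malonates with dibenzoyl peroxide and the achiral oxidation of ketone enolates with 16, the two independent events on the C2-symmetric substrate should statistically enrich the homochiral product once the meso-like (2R,2'S) diastereomer is removed on silica, and the catalyst series (cinchonidinium or its pseudo-enantiomeric cinchoninium) that gives the sense shown has to be fixed on a monomeric model ketone.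

Step 9
Reactants: 17 (2S,2'S)-6,6'-bis(benzyloxy)-4,4',5,5'-tetramethoxy-2,2'-dimethyl-3,3'-dioxo-2,2',3,3'-tetrahydro-[7,7'-bibenzofuran]-2,2'-diyl dibenzyl bis(carbonate)
Product: 19 (2R,2'R)-2,2',6,6'-tetrahydroxy-4,4',5,5'-tetramethoxy-2,2'-dimethyl-[7,7'-bibenzofuran]-3,3'(2H,2'H)-dione (target), via bis(hydrogen carbonate) 18 (not isolated)
Conditions: H2 (1 atm), 10% Pd/C, EtOAc, rt
Reagents that add atoms: none
Why: Heterogeneous hydrogenolysis cleaves the two aryl benzyl ethers and the two benzyl carbonates, and the carbonic acid monoesters 18 lose CO2, so both hemiketal hydroxyls appear under neutral aprotic conditions with the C2–O bonds untouched (retention), after which the product should be kept cold and away from acid or base.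

**Compound list**

1 | 2,3-dimethoxybenzene-1,4-diol | COc1c(O)ccc(O)c1OC | starting material
2 | 4-hydroxy-2,3-dimethoxyphenyl N-isopropylcarbamate | COc1c(O)ccc(OC(=O)NC(C)C)c1OC | intermediate
3 | 2,2'-dihydroxy-3,3',4,4'-tetramethoxy-[1,1'-biphenyl]-5,5'-diyl bis(N-isopropylcarbamate) | COc1c(O)c(-c2c(O)c(OC)c(OC)c(OC(=O)NC(C)C)c2)cc(OC(=O)NC(C)C)c1OC | intermediate
4 | 2,2'-bis(benzyloxy)-3,3',4,4'-tetramethoxy-[1,1'-biphenyl]-5,5'-diyl bis(N-isopropylcarbamate) | COc1c(OCc3ccccc3)c(-c2c(OCc3ccccc3)c(OC)c(OC)c(OC(=O)NC(C)C)c2)cc(OC(=O)NC(C)C)c1OC | intermediate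
5 | bis[N-(tert-butyldimethylsilyl)-N-isopropylcarbamate] of 4 (formed in situ) | COc1c(OCc3ccccc3)c(-c2c(OCc3ccccc3)c(OC)c(OC)c(OC(=O)N(C(C)C)[Si](C)(C)C(C)(C)C)c2)cc(OC(=O)N(C(C)C)[Si](C)(C)C(C)(C)C)c1OC | intermediate
6 | 6,6'-dilithio derivative of 5 (formed in situ) | COc1c(OCc3ccccc3)c(-c2c(OCc3ccccc3)c(OC)c(OC)c(OC(=O)N(C(C)C)[Si](C)(C)C(C)(C)C)c2[Li])c([Li])c(OC(=O)N(C(C)C)[Si](C)(C)C(C)(C)C)c1OC | intermediate
7 | 6,6'-bis(trimethylsilyl) derivative of 5 (formed in situ) | COc1c(OCc3ccccc3)c(-c2c(OCc3ccccc3)c(OC)c(OC)c(OC(=O)N(C(C)C)[Si](C)(C)C(C)(C)C)c2[Si](C)(C)C)c([Si](C)(C)C)c(OC(=O)N(C(C)C)[Si](C)(C)C(C)(C)C)c1OC | intermediate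
8 | 2,2'-bis(benzyloxy)-3,3',4,4'-tetramethoxy-6,6'-bis(trimethylsilyl)-[1,1'-biphenyl]-5,5'-diyl bis(N-isopropylcarbamate) | COc1c(OCc3ccccc3)c(-c2c(OCc3ccccc3)c(OC)c(OC)c(OC(=O)NC(C)C)c2[Si](C)(C)C)c([Si](C)(C)C)c(OC(=O)NC(C)C)c1OC | intermediate
9 | 2,2'-bis(benzyloxy)-3,3',4,4'-tetramethoxy-6,6'-bis(trimethylsilyl)-[1,1'-biphenyl]-5,5'-diol (formed in situ as its phenoxide) | COc1c(OCc3ccccc3)c(-c2c(OCc3ccccc3)c(OC)c(OC)c(O)c2[Si](C)(C)C)c([Si](C)(C)C)c(O)c1OC | intermediate
10 | 2,2'-bis(benzyloxy)-3,3',4,4'-tetramethoxy-6,6'-bis(trimethylsilyl)-[1,1'-biphenyl]-5,5'-diyl bis(trifluoromethanesulfonate) | COc1c(OCc3ccccc3)c(-c2c(OCc3ccccc3)c(OC)c(OC)c(OS(=O)(=O)C(F)(F)F)c2[Si](C)(C)C)c([Si](C)(C)C)c(OS(=O)(=O)C(F)(F)F)c1OC | intermediate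
11 | 2-hydroxy-N,N-dimethylpropanamide (racemic) | CC(O)C(=O)N(C)C | starting material
12 | sodium 1-(dimethylamino)-1-oxopropan-2-olate (formed in situ) | CC([O-])C(=O)N(C)C.[Na+] | intermediate
13 | disodium 6,6'-bis(benzyloxy)-3,3'-bis(dimethylamino)-4,4',5,5'-tetramethoxy-2,2'-dimethyl-2,2',3,3'-tetrahydro-[7,7'-bibenzofuran]-3,3'-diolate (formed in situ, stereoisomer mixture) | COc1c(OCc4ccccc4)c(-c2c(OCc4ccccc4)c(OC)c(OC)c3c2OC(C)C3([O-])N(C)C)c2c(c1OC)C([O-])(N(C)C)C(C)O2.[Na+].[Na+] | intermediate
14 | 6,6'-bis(benzyloxy)-4,4',5,5'-tetramethoxy-2,2'-dimethyl-[7,7'-bibenzofuran]-3,3'(2H,2'H)-dione (C2/C2' epimer mixture) | COc1c(OCc4ccccc4)c(-c2c(OCc4ccccc4)c(OC)c(OC)c3c2OC(C)C3=O)c2c(c1OC)C(=O)C(C)O2 | intermediate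
15 | benzyl chloroformate | O=C(Cl)OCc1ccccc1 | starting material
16 | dibenzyl peroxydicarbonate | O=C(OCc1ccccc1)OOC(=O)OCc1ccccc1 | intermediate
17 | (2S,2'S)-6,6'-bis(benzyloxy)-4,4',5,5'-tetramethoxy-2,2'-dimethyl-3,3'-dioxo-2,2',3,3'-tetrahydro-[7,7'-bibenzofuran]-2,2'-diyl dibenzyl bis(carbonate) | COc1c(OCc4ccccc4)c(-c2c(OCc4ccccc4)c(OC)c(OC)c3c2O[C@@](C)(OC(=O)OCc4ccccc4)C3=O)c2c(c1OC)C(=O)[C@](C)(OC(=O)OCc4ccccc4)O2 | intermediate
18 | (2S,2'S)-6,6'-dihydroxy-4,4',5,5'-tetramethoxy-2,2'-dimethyl-3,3'-dioxo-2,2',3,3'-tetrahydro-[7,7'-bibenzofuran]-2,2'-diyl bis(hydrogen carbonate) (formed in situ) | COc1c(O)c(-c2c(O)c(OC)c(OC)c3c2O[C@@](C)(OC(=O)O)C3=O)c2c(c1OC)C(=O)[C@](C)(OC(=O)O)O2 | intermediate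
19 | (2R,2'R)-2,2',6,6'-tetrahydroxy-4,4',5,5'-tetramethoxy-2,2'-dimethyl-[7,7'-bibenzofuran]-3,3'(2H,2'H)-dione | COc1c(O)c(-c2c(O)c(OC)c(OC)c3c2O[C@@](C)(O)C3=O)c2c(c1OC)C(=O)[C@](C)(O)O2 | target

**Step count and risks**

Total step count: 9. Longest linear sequence: 8 steps (1 to 19 through steps 1–6, 8 and 9); step 7 prepares the oxidant 16.

Steps most likely to fail:

Step 6 (Proposed new method). The alkoxide may attack the sulfonyl sulfur of the triflate before fluoride-induced elimination. The aryl group at C7 may slow or misdirect addition at C7a. The aryl anion may be intercepted before it closes onto the amide. The fallback separates the two bond formations using known chemistry and sets out from 10. Aryne generation (CsF, MeCN, rt) in the presence of neutral ethyl (S)-lactate (C[C@H](O)C(=O)OCC) should give, by the known O–H insertion of alcohols into arynes with the same C4-methoxy-directed regiochemistry, diethyl (2S,2'S)-2,2'-{[2,2'-bis(benzyloxy)-3,3',4,4'-tetramethoxy-(1,1'-biphenyl)-6,6'-diyl]bis(oxy)}dipropanoate F1. Saponification (LiOH, THF/H2O) should give (2S,2'S)-2,2'-{[2,2'-bis(benzyloxy)-3,3',4,4'-tetramethoxy-(1,1'-biphenyl)-6,6'-diyl]bis(oxy)}dipropanoic acid F2. Intramolecular Friedel–Crafts acylation of the strongly activated C3a–H positions (TFAA, CH2Cl2, 0 °C) should then close both furanone rings, and the fallback returns to the route at 14, whose C2/C2' configuration is immaterial because step 8 passes through the enolate.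

Step 8 (Proposed new method). Facial discrimination by the ammonium enolate may be poor, an uncatalysed background oxygenation may run at the solid base, the enolate may be acylated at oxygen, or adventitious air may autoxidise it. The fallback sets out from 14. Stoichiometric enolate formation (KN(SiMe3)2, THF, −78 °C) and the known achiral oxygenation with 16 should give 6,6'-bis(benzyloxy)-4,4',5,5'-tetramethoxy-2,2'-dimethyl-3,3'-dioxo-2,2',3,3'-tetrahydro-[7,7'-bibenzofuran]-2,2'-diyl dibenzyl bis(carbonate) F3 as the mixture of all C2/C2' stereoisomers. This is configurationally stable as a ketal carbonate; the meso-like isomer is removed on silica and the homochiral pair is resolved by preparative chromatography on a chiral stationary phase. The fallback returns to the route at 17.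

Step 4. The second lithiation or the silyl quench next to the biaryl axis may stay incomplete, a benzylic position may be lithiated and undergo Wittig rearrangement, or anionic Fries migration of the carbamate may set in. The fallback sets out from 4. Carbamate cleavage (DBU, Et2NH, MeCN, 40 °C) should give 2,2'-bis(benzyloxy)-3,3',4,4'-tetramethoxy-[1,1'-biphenyl]-5,5'-diol F4. Bromination at the only free ring position, ortho to each hydroxyl (NBS, CH2Cl2, −20 °C), should give 2,2'-bis(benzyloxy)-6,6'-dibromo-3,3',4,4'-tetramethoxy-[1,1'-biphenyl]-5,5'-diol F5. O-Silylation ((Me3Si)2NH, THF, 65 °C) should give [2,2'-bis(benzyloxy)-6,6'-dibromo-3,3',4,4'-tetramethoxy-(1,1'-biphenyl)-5,5'-diyl]bis(oxy)bis(trimethylsilane) F6. Bromine–lithium exchange (n-BuLi, THF, −78 °C) triggers the retro-Brook oxygen-to-carbon silyl shift to the lithium phenoxide of 9, which is triflated in the same flask (Tf2O, −78 °C to 0 °C). The fallback returns to the route at 10.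

Further compounds
F1 | step 6 | diethyl (2S,2'S)-2,2'-{[2,2'-bis(benzyloxy)-3,3',4,4'-tetramethoxy-(1,1'-biphenyl)-6,6'-diyl]bis(oxy)}dipropanoate | COc1c(OCc3ccccc3)c(-c2c(OCc3ccccc3)c(OC)c(OC)cc2O[C@@H](C)C(=O)OCC)c(O[C@@H](C)C(=O)OCC)cc1OC
F2 | step 6 | (2S,2'S)-2,2'-{[2,2'-bis(benzyloxy)-3,3',4,4'-tetramethoxy-(1,1'-biphenyl)-6,6'-diyl]bis(oxy)}dipropanoic acid | COc1c(OCc3ccccc3)c(-c2c(OCc3ccccc3)c(OC)c(OC)cc2O[C@@H](C)C(=O)O)c(O[C@@H](C)C(=O)O)cc1OC
F3 | step 8 | 6,6'-bis(benzyloxy)-4,4',5,5'-tetramethoxy-2,2'-dimethyl-3,3'-dioxo-2,2',3,3'-tetrahydro-[7,7'-bibenzofuran]-2,2'-diyl dibenzyl bis(carbonate), mixture of C2/C2' stereoisomers | COc1c(OCc4ccccc4)c(-c2c(OCc4ccccc4)c(OC)c(OC)c3c2OC(C)(OC(=O)OCc4ccccc4)C3=O)c2c(c1OC)C(=O)C(C)(OC(=O)OCc4ccccc4)O2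
F4 | step 4 | 2,2'-bis(benzyloxy)-3,3',4,4'-tetramethoxy-[1,1'-biphenyl]-5,5'-diol | COc1c(OCc3ccccc3)c(-c2c(OCc3ccccc3)c(OC)c(OC)c(O)c2)cc(O)c1OC
F5 | step 4 | 2,2'-bis(benzyloxy)-6,6'-dibromo-3,3',4,4'-tetramethoxy-[1,1'-biphenyl]-5,5'-diol | COc1c(OCc3ccccc3)c(-c2c(OCc3ccccc3)c(OC)c(OC)c(O)c2Br)c(Br)c(O)c1OC
F6 | step 4 | [2,2'-bis(benzyloxy)-6,6'-dibromo-3,3',4,4'-tetramethoxy-(1,1'-biphenyl)-5,5'-diyl]bis(oxy)bis(trimethylsilane) | COc1c(OCc3ccccc3)c(-c2c(OCc3ccccc3)c(OC)c(OC)c(O[Si](C)(C)C)c2Br)c(Br)c(O[Si](C)(C)C)c1OC
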